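**Plan**

- Numbering runs along the chain from the CH2 on the furan (C5) to the lactone carbonyl (C19). Retrosynthetically the two acetates come off, the C10–O bond is traced back to a C10–B bond, and C8–C9 and C10–C11 are cut together, so that C9–C10 becomes a vinyl unit.
- Enabling feature: the C9H2–C10H(O) pair sits between two E-trisubstituted alkenes, with C10 on alkenyl carbon C11 and C9 on alkenyl carbon C8. A vinylboron ate complex can therefore take the C11 alkenyl group on C10 (1,2-shift from boron) and the C8 alkenyl group on C9 (from palladium).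
- Forward: an E-alkenyl iodide (furan plus C5–C8) is made from 3-furaldehyde and an E-alkenylboronate (C11–C19) from 4-pentyn-1-ol. The only ring formed, the γ-lactone, closes by 5-exo opening of an epoxide before the fragments meet. The coupling joins three pieces and closes no ring; C–B oxidation, desilylation and double acetylation finish.
- Stereochemistry: C15 and C16 come from Shi epoxidation of the E-C15=C16 alkene and lactonisation with inversion at C16. C10 comes from the chiral ferrocenyl diphosphine on palladium, then C–B oxidation with retention. The E alkenes come from syn carboalumination (C11=C12), syn hydrozirconation (C7=C8) and a chair Johnson–Claisen rearrangement (C15=C16, transient).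

Key step: step 15

Assumption: the (Rp,Rp) enantiomer of MandyPhos, 1,1'-bis[bis(4-methoxy-3,5-dimethylphenyl)phosphino]-2,2'-bis[(S)-α-(dimethylamino)benzyl]ferrocene, is taken as the one that gives the 10S boronate when an alkenyl group migrates; if the sense is the opposite, the (Sp,Sp) antipode is used under identical conditions.

**Route**

Step 1
Reactants: 1 3-furaldehyde; 2 methyl (triphenylphosphoranylidene)acetate
Product: 3 methyl (E)-3-(furan-3-yl)acrylate
Conditions: CH2Cl2, rt
Reagents that add atoms: none
Why: Wittig olefination with a stabilised ylide should give the E-acrylate and brings in C6 and C7.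

Step 2
Reactants: 3 methyl (E)-3-(furan-3-yl)acrylate
Product: 4 methyl 3-(furan-3-yl)propanoate
Conditions: NaBH4, NiCl2·6H2O (cat.), MeOH, 0 °C
Reagents that add atoms: none
Why: Conjugate reduction by nickel boride formed in the flask should saturate only the electron-poor C=C and leave the aromatic furan and the ester alone.

Step 3
Reactants: 4 methyl 3-(furan-3-yl)propanoate
Product: 5 3-(furan-3-yl)propanal
Conditions: i-Bu2AlH (1.05 equiv), CH2Cl2, −78 °C; aq. Rochelle salt
Reagents that add atoms: none
Why: Partial ester reduction with i-Bu2AlH at −78 °C should stop at the aluminium hemiacetal, which releases the aldehyde on work-up.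

Step 4
Reactants: 5 3-(furan-3-yl)propanal
Product: 6 3-(4,4-dibromobut-3-en-1-yl)furan
Conditions: CBr4, PPh3, Et3N, CH2Cl2, 0 °C
Reagents that add atoms: carbon tetrabromide, BrC(Br)(Br)Br
Why: The first stage of the Corey–Fuchs sequence (dibromo-olefination) adds carbon C8, and Et3N keeps the medium non-acidic for the furan.

Step 5
Reactants: 6 3-(4,4-dibromobut-3-en-1-yl)furan
Product: 8 3-(pent-3-yn-1-yl)furan, via lithium acetylide 7 (not isolated)
Conditions: n-BuLi (2.1 equiv), THF, −78 °C; MeI, −78 °C to rt
Reagents that add atoms: iodomethane, CI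
Why: In the second stage of the Corey–Fuchs sequence, bromine–lithium exchange, 1,2-shift and deprotonation give the acetylide, which MeI should methylate on carbon to install the C8 methyl group.

Step 6
Reactants: 8 3-(pent-3-yn-1-yl)furan
Product: 10 (E)-3-(4-iodopent-3-en-1-yl)furan, via alkenylzirconocene chloride 9 (not isolated)
Conditions: Cp2Zr(H)Cl (2.5 equiv), THF, 50 °C; I2, 0 °C
Reagents that add atoms: iodine, [I][I]
Why: Hydrozirconation with excess Schwartz reagent is a syn addition that should equilibrate zirconium onto the less hindered, methyl-bearing carbon C8, and iodinolysis with retention then places iodine trans to C6.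

Step 7
Reactants: 11 4-pentyn-1-ol
Product: 13 (E)-5-iodo-4-methylpent-4-en-1-ol, via alkenylalane 12 (not isolated)
Conditions: Me3Al (3 equiv), Cp2ZrCl2 (0.25 equiv), CH2Cl2, 0 °C to rt; I2, THF, −30 to 0 °C
Reagents that add atoms: trimethylaluminium, C[Al](C)C; iodine, [I][I]
Why: Zirconium-catalysed Negishi carboalumination adds methyl (to the internal carbon, C12) and aluminium syn across the alkyne, and iodinolysis with retention should fix the E-C11=C12 alkene.

Step 8
Reactants: 13 (E)-5-iodo-4-methylpent-4-en-1-ol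
Product: 14 (E)-5-iodo-4-methylpent-4-enal
Conditions: Dess–Martin periodinane, NaHCO3, CH2Cl2, 0 °C to rt
Reagents that add atoms: none
Why: Buffered Dess–Martin oxidation of the primary alcohol should not touch the alkenyl iodide.

Step 9
Reactants: 14 (E)-5-iodo-4-methylpent-4-enal; 15 isopropenylmagnesium bromide
Product: 16 rac-(E)-7-iodo-2,6-dimethylhepta-1,6-dien-3-ol
Conditions: THF, −78 to 0 °C; aq. NH4Cl
Reagents that add atoms: none
Why: Grignard 1,2-addition to the aldehyde builds C15–C16; the racemic carbinol centre is erased in the next step.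

Step 10
Reactants: 16 rac-(E)-7-iodo-2,6-dimethylhepta-1,6-dien-3-ol; 17 triethyl orthoacetate
Product: 19 ethyl (4E,8E)-9-iodo-4,8-dimethylnona-4,8-dienoate, via ketene acetal 18 (not isolated)
Conditions: EtCO2H (cat.), 140 °C, EtOH distilled off
Reagents that add atoms: none
Why: Johnson–Claisen rearrangement through a chair transition state with the C14 chain equatorial should give the E-C15=C16 alkene and adds C17–C19.

Step 11
Reactants: 19 ethyl (4E,8E)-9-iodo-4,8-dimethylnona-4,8-dienoate
Product: 21 (5S)-5-[(1R,4E)-1-hydroxy-5-iodo-4-methylpent-4-en-1-yl]-5-methyloxolan-2-one, via epoxy ester 20 (not isolated)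
Conditions: D-fructose-derived Shi ketone (0.3 equiv), KHSO5 (Oxone), K2CO3, Bu4NHSO4, Na2B4O7 buffer, MeCN–CH2(OMe)2, 0 °C; extraction; camphorsulfonic acid (cat.), wet CH2Cl2, rt
Reagents that add atoms: potassium peroxymonosulfate, [K+].[O-]S(=O)(=O)OO; water, O
Why: Shi asymmetric epoxidation with the D-fructose-derived ketone (1,2:4,5-di-O-isopropylidene-D-erythro-2,3-hexodiulo-2,6-pyranose) should attack the electron-rich C15=C16 alkene rather than the deactivated iodoalkene and give the (15R,16R)-epoxide, and acid-promoted 5-exo attack of the ester carbonyl on the tertiary carbon C16 with inversion then sets 16S beside 15R.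

Step 12
Reactants: 21 (5S)-5-[(1R,4E)-1-hydroxy-5-iodo-4-methylpent-4-en-1-yl]-5-methyloxolan-2-one
Product: 22 (5S)-5-[(1R,4E)-1-(tert-butyldimethylsilyloxy)-5-iodo-4-methylpent-4-en-1-yl]-5-methyloxolan-2-one
Conditions: TBSOTf, 2,6-lutidine, CH2Cl2, −78 to 0 °C
Reagents that add atoms: tert-butyldimethylsilyl triflate, CC(C)(C)[Si](C)(C)OS(=O)(=O)C(F)(F)F
Why: Silylation with the silyl triflate should cap the hindered C15 alcohol so that it cannot quench vinyllithium later.

Step 13
Reactants: 22 (5S)-5-[(1R,4E)-1-(tert-butyldimethylsilyloxy)-5-iodo-4-methylpent-4-en-1-yl]-5-methyloxolan-2-one; 23 bis(pinacolato)diboron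
Product: 24 (5S)-5-[(1R,4E)-1-(tert-butyldimethylsilyloxy)-4-methyl-5-(4,4,5,5-tetramethyl-1,3,2-dioxaborolan-2-yl)pent-4-en-1-yl]-5-methyloxolan-2-one
Conditions: PdCl2(PPh3)2 (3 mol %), PPh3 (6 mol %), KOPh, toluene, 50 °C
Reagents that add atoms: none
Why: Miyaura borylation of the alkenyl iodide proceeds with retention of the E geometry, and the weak base KOPh should spare the lactone and the silyl ether.

Step 14
Reactants: 25 tetravinylstannane
Product: 26 vinyllithium
Conditions: n-BuLi (4 equiv), pentane, rt; solid washed with pentane, dissolved in THF, titrated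
Reagents that add atoms: n-butyllithium, [Li]CCCC
Why: Tin–lithium exchange should give halide-free vinyllithium, which matters because lithium halides would block the cationic palladium of the next step.

Step 15
Reactants: 24 alkenylboronate (C11–C19); 26 vinyllithium; 10 (E)-3-(4-iodopent-3-en-1-yl)furan
Product: 28 (5S)-5-[(1R,4E,6S,8E)-1-(tert-butyldimethylsilyloxy)-11-(furan-3-yl)-4,8-dimethyl-6-(4,4,5,5-tetramethyl-1,3,2-dioxaborolan-2-yl)undeca-4,8-dien-1-yl]-5-methyloxolan-2-one, via lithium borate complex 27 (not isolated)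
Conditions: 24, THF, −78 °C; 26 (1.0 equiv), −78 to 0 °C; then Pd(OAc)2 (3 mol %), (Rp,Rp)-MandyPhos (3.6 mol %), 10 (1.1 equiv), KOTf (2 equiv), THF, 60 °C
Reagents that add atoms: none
Why: Vinyllithium adds to the boron of 24 to give borate 27, zerovalent palladium carrying the diphosphine inserts into the C–I bond of 10, KOTf removes the iodide as KI, and the cationic divalent alkenylpalladium binds the unsubstituted vinyl group of 27, which triggers a 1,2-shift of the C11 alkenyl group from boron to C10 while palladium bonds C9; reductive elimination then forms C8–C9. The closest known reaction type is the palladium-catalysed enantioselective conjunctive cross-coupling of bis(alkenyl)borates with C(sp2) electrophiles, which gives chiral allylic boronates. No ring is closed. The C10 stereocentre is set by the chiral ferrocenyl diphosphine, which decides the face of the vinyl group that palladium takes, the distant C15 and C16 centres having no say, and both alkenyl groups are transferred with retention, so the two E alkenes should arrive unchanged. The step needs the vinyl group to act as acceptor and not to migrate (palladium prefers the least substituted alkene), the 1,2-shift to beat direct transmetalation (bidentate ligand and a non-coordinating triflate counter-ion), and borate formation to beat addition to the lactone (one equivalent of vinyllithium at −78 °C, where complexation to the boronic ester is the faster process).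

Step 16
Reactants: 28 C10 pinacol boronate
Product: 29 (5S)-5-[(1R,4E,6S,8E)-1-(tert-butyldimethylsilyloxy)-11-(furan-3-yl)-6-hydroxy-4,8-dimethylundeca-4,8-dien-1-yl]-5-methyloxolan-2-one
Conditions: 30% H2O2, pH 7 phosphate buffer, THF, 0 °C to rt
Reagents that add atoms: hydrogen peroxide, OO
Why: Oxidation of the C–B bond by hydroperoxide goes through a 1,2-shift from boron to oxygen with retention at C10, and the neutral buffer should protect the lactone.

Step 17
Reactants: 29 C10 alcohol with C15 silyl ether
Product: 30 (5S)-5-[(1R,4E,6S,8E)-11-(furan-3-yl)-1,6-dihydroxy-4,8-dimethylundeca-4,8-dien-1-yl]-5-methyloxolan-2-one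
Conditions: Bu4NF, AcOH, THF, rt
Reagents that add atoms: none
Why: Fluoride-mediated desilylation buffered with acetic acid should free the C15 alcohol without opening the lactone or ionising the allylic alcohol.

Step 18
Reactants: 30 diol
Product: 31 Irciformonin F
Conditions: Ac2O, pyridine, 4-(dimethylamino)pyridine (cat.), CH2Cl2, 0 °C to rt
Reagents that add atoms: acetic anhydride, CC(=O)OC(C)=O
Why: Nucleophile-catalysed acetylation should esterify both secondary alcohols in one operation without touching any stereocentre.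

**Compound list**

1 | 3-furaldehyde | O=Cc1ccoc1 | starting material
2 | methyl (triphenylphosphoranylidene)acetate | COC(=O)C=P(c1ccccc1)(c1ccccc1)c1ccccc1 | starting material
3 | methyl (E)-3-(furan-3-yl)acrylate | COC(=O)/C=C/c1ccoc1 | intermediate
4 | methyl 3-(furan-3-yl)propanoate | COC(=O)CCc1ccoc1 | intermediate
5 | 3-(furan-3-yl)propanal | O=CCCc1ccoc1 | intermediate
6 | 3-(4,4-dibromobut-3-en-1-yl)furan | BrC(Br)=CCCc1ccoc1 | intermediate
7 | [4-(furan-3-yl)but-1-yn-1-yl]lithium | [Li]C#CCCc1ccoc1 | intermediate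
8 | 3-(pent-3-yn-1-yl)furan | CC#CCCc1ccoc1 | intermediate
9 | chlorobis(cyclopentadienyl)[(E)-5-(furan-3-yl)pent-2-en-2-yl]zirconium | Cl[Zr](C1C=CC=C1)(C1C=CC=C1)/C(C)=C/CCc1ccoc1 | intermediate
10 | (E)-3-(4-iodopent-3-en-1-yl)furan | I/C(C)=C/CCc1ccoc1 | intermediate
11 | 4-pentyn-1-ol | C#CCCCO | starting material
12 | (E)-alkenyl(dimethyl)alane of 4-pentyn-1-ol, oxygen bound as O–AlMe2 | C[Al](C)/C=C(\C)CCCO[Al](C)C | intermediate
13 | (E)-5-iodo-4-methylpent-4-en-1-ol | I/C=C(\C)CCCO | intermediate
14 | (E)-5-iodo-4-methylpent-4-enal | I/C=C(\C)CCC=O | intermediate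
15 | isopropenylmagnesium bromide | C=C(C)[Mg]Br | starting material
16 | rac-(E)-7-iodo-2,6-dimethylhepta-1,6-dien-3-ol | C=C(C)C(O)CC/C(C)=C/I | intermediate
17 | triethyl orthoacetate | CC(OCC)(OCC)OCC | starting material
18 | (E)-3-[(1-ethoxyethenyl)oxy]-7-iodo-2,6-dimethylhepta-1,6-diene | C=C(OCC)OC(CC/C(C)=C/I)C(C)=C | intermediate
19 | ethyl (4E,8E)-9-iodo-4,8-dimethylnona-4,8-dienoate | CCOC(=O)CC/C(C)=C/CC/C(C)=C/I | intermediate
20 | ethyl 3-[(2R,3R)-3-[(3E)-4-iodo-3-methylbut-3-en-1-yl]-2-methyloxiran-2-yl]propanoate | CCOC(=O)CC[C@@]1(C)O[C@@H]1CC/C(C)=C/I | intermediate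
21 | (5S)-5-[(1R,4E)-1-hydroxy-5-iodo-4-methylpent-4-en-1-yl]-5-methyloxolan-2-one | I/C=C(\C)CC[C@@H](O)[C@]1(C)CCC(=O)O1 | intermediate
22 | (5S)-5-[(1R,4E)-1-(tert-butyldimethylsilyloxy)-5-iodo-4-methylpent-4-en-1-yl]-5-methyloxolan-2-one | I/C=C(\C)CC[C@@H](O[Si](C)(C)C(C)(C)C)[C@]1(C)CCC(=O)O1 | intermediate
23 | bis(pinacolato)diboron | CC1(C)OB(OC1(C)C)B1OC(C)(C)C(C)(C)O1 | starting material
24 | (5S)-5-[(1R,4E)-1-(tert-butyldimethylsilyloxy)-4-methyl-5-(4,4,5,5-tetramethyl-1,3,2-dioxaborolan-2-yl)pent-4-en-1-yl]-5-methyloxolan-2-one | CC1(C)OB(/C=C(\C)CC[C@@H](O[Si](C)(C)C(C)(C)C)[C@]2(C)CCC(=O)O2)OC1(C)C | intermediate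
25 | tetravinylstannane | C=C[Sn](C=C)(C=C)C=C | starting material
26 | vinyllithium | [Li]C=C | intermediate
27 | lithium ethenyl[(1E,5R)-5-(tert-butyldimethylsilyloxy)-2-methyl-5-[(2S)-2-methyl-5-oxooxolan-2-yl]pent-1-en-1-yl](pinacolato)borate | [Li+].C=C[B-]1(OC(C)(C)C(C)(C)O1)/C=C(\C)CC[C@@H](O[Si](C)(C)C(C)(C)C)[C@]2(C)CCC(=O)O2 | intermediate
28 | (5S)-5-[(1R,4E,6S,8E)-1-(tert-butyldimethylsilyloxy)-11-(furan-3-yl)-4,8-dimethyl-6-(4,4,5,5-tetramethyl-1,3,2-dioxaborolan-2-yl)undeca-4,8-dien-1-yl]-5-methyloxolan-2-one | CC1(C)OB(OC1(C)C)[C@H](/C=C(\C)CC[C@@H](O[Si](C)(C)C(C)(C)C)[C@]2(C)CCC(=O)O2)C/C(C)=C/CCc2ccoc2 | intermediate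
29 | (5S)-5-[(1R,4E,6S,8E)-1-(tert-butyldimethylsilyloxy)-11-(furan-3-yl)-6-hydroxy-4,8-dimethylundeca-4,8-dien-1-yl]-5-methyloxolan-2-one | O[C@H](/C=C(\C)CC[C@@H](O[Si](C)(C)C(C)(C)C)[C@]1(C)CCC(=O)O1)C/C(C)=C/CCc1ccoc1 | intermediate
30 | (5S)-5-[(1R,4E,6S,8E)-11-(furan-3-yl)-1,6-dihydroxy-4,8-dimethylundeca-4,8-dien-1-yl]-5-methyloxolan-2-one | O[C@H](/C=C(\C)CC[C@@H](O)[C@]1(C)CCC(=O)O1)C/C(C)=C/CCc1ccoc1 | intermediate
31 | Irciformonin F, (1R,4E,6S,8E)-11-(furan-3-yl)-4,8-dimethyl-1-[(2S)-2-methyl-5-oxooxolan-2-yl]undeca-4,8-diene-1,6-diyl diacetate | CC(=O)O[C@H](/C=C(\C)CC[C@@H](OC(C)=O)[C@]1(C)CCC(=O)O1)C/C(C)=C/CCc1ccoc1 | target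

**Count and risks**

Total: 18 steps. Longest linear sequence: 11 steps (4-pentyn-1-ol through steps 7–13 and 15–18).

Steps most likely to fail:

1. Step 15. Four things can go wrong as processes:
   - vinyllithium adds to the lactone carbonyl in competition with borate formation;
   - iodide stays on palladium and blocks binding of the vinyl group;
   - an alkenyl group transfers directly to palladium instead of undergoing the 1,2-shift;
   - the ligand discriminates the two faces of the vinyl group poorly.

   The fallback builds C10 by carbonyl chemistry; it sets out from 10 and 22 and returns at 29. Iodide 10 is lithiated (t-BuLi, Et2O, −78 °C) and opened onto ethylene oxide (BF3·OEt2) to give (E)-6-(furan-3-yl)-3-methylhex-3-en-1-ol F1. Dess–Martin oxidation gives (E)-6-(furan-3-yl)-3-methylhex-3-enal F2, which is used at once. Nozaki–Hiyama–Kishi coupling of F2 with iodide 22 (CrCl2, NiCl2 cat., DMSO) should give the C10 carbinol as a mixture of epimers F3. Dess–Martin oxidation gives the dienone F4, and Corey–Bakshi–Shibata reduction with (R)-2-methyl-CBS-oxazaborolidine and catecholborane (the alkenyl group as the large substituent) should give the 10S alcohol 29.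

2. Step 11. The dioxirane may discriminate the alkene faces insufficiently, the iodoalkene may be oxidised as well, or the epoxide may open without clean inversion at C16.

   The fallback sets C15 and C16 on the allylic alcohol; it sets out from 16 and returns at 22. Sharpless kinetic-resolution epoxidation of racemic 16 (Ti(OiPr)4, D-(−)-diisopropyl tartrate, t-BuOOH, 4 Å sieves, CH2Cl2, −20 °C, stopped near half conversion) should convert the R enantiomer into the erythro epoxy alcohol (1R,4E)-5-iodo-4-methyl-1-[(2S)-2-methyloxiran-2-yl]pent-4-en-1-ol F5. Silylation (TBSCl, imidazole, DMF) gives the silyl ether F6, which blocks Payne rearrangement. Diethyl malonate with NaOEt in EtOH opens the epoxide at its CH2 and lactonises to the 3-ethoxycarbonyl lactone F7. Krapcho dealkoxycarbonylation (LiCl, wet DMSO, 140 °C) then gives 22.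

3. Step 6. Zirconium may end on C7 as well as on C8, so that a regioisomeric iodide is carried forward.

   The fallback fixes the position of the metal by the position of a halogen; it sets out from 6 and returns at 10. Dehydrobromination of 6 (NaN(SiMe3)2, THF, −78 °C) gives 3-(4-bromobut-3-yn-1-yl)furan F8. Syn hydroboration with HBBr2·SMe2 (boron to the brominated carbon) and esterification with pinacol give the (Z)-1-bromoalkenylboronate F9. Negishi coupling with MeZnCl and Pd(PPh3)4 replaces bromine by methyl with retention to give the (Z)-alkenylboronate F10. Iodination with NaOH and I2 (retention, furan inert to I2) gives 10.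

Further compounds
F1 | step 15 | (E)-6-(furan-3-yl)-3-methylhex-3-en-1-ol | OCC/C(C)=C/CCc1ccoc1
F2 | step 15 | (E)-6-(furan-3-yl)-3-methylhex-3-enal | O=CC/C(C)=C/CCc1ccoc1
F3 | step 15 | C10-epimeric mixture of 29 | OC(/C=C(\C)CC[C@@H](O[Si](C)(C)C(C)(C)C)[C@]1(C)CCC(=O)O1)C/C(C)=C/CCc1ccoc1
F4 | step 15 | C10 ketone (dienone) corresponding to 29 | O=C(/C=C(\C)CC[C@@H](O[Si](C)(C)C(C)(C)C)[C@]1(C)CCC(=O)O1)C/C(C)=C/CCc1ccoc1
F5 | step 11 | (1R,4E)-5-iodo-4-methyl-1-[(2S)-2-methyloxiran-2-yl]pent-4-en-1-ol | I/C=C(\C)CC[C@@H](O)[C@]1(C)CO1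
F6 | step 11 | tert-butyldimethylsilyl ether of F5 | I/C=C(\C)CC[C@@H](O[Si](C)(C)C(C)(C)C)[C@]1(C)CO1
F7 | step 11 | ethyl (5S)-5-[(1R,4E)-1-(tert-butyldimethylsilyloxy)-5-iodo-4-methylpent-4-en-1-yl]-5-methyl-2-oxooxolane-3-carboxylate | I/C=C(\C)CC[C@@H](O[Si](C)(C)C(C)(C)C)[C@]1(C)CC(C(=O)OCC)C(=O)O1
F8 | step 6 | 3-(4-bromobut-3-yn-1-yl)furan | BrC#CCCc1ccoc1
F9 | step 6 | (Z)-2-[1-bromo-4-(furan-3-yl)but-1-en-1-yl]-4,4,5,5-tetramethyl-1,3,2-dioxaborolane | Br/C(B1OC(C)(C)C(C)(C)O1)=C\CCc1ccoc1
F10 | step 6 | (Z)-2-[5-(furan-3-yl)pent-2-en-2-yl]-4,4,5,5-tetramethyl-1,3,2-dioxaborolane | C/C(B1OC(C)(C)C(C)(C)O1)=C\CCc1ccoc1
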